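The target is traced back to a fully aromatic diarylmethane. In it, ring B is the finished 8-butyryl-5,7-dihydroxy-2,2-dimethylchromene and ring A is still a butyrylphloroglucinol. The closing operation puts both methyl groups on C6 of ring A. This is that ring's only sp3 carbon and, in the precursor, the only carbon of either benzene ring that still bears hydrogen. The second methylation blocks rearomatisation and leaves the enolised cyclohexadienone. The precursor is built convergently from one batch of butyrylphloroglucinol. Part is annulated to the chromene, whose single free carbon is aminomethylated, and the derived quinone methide is captured by the rest. No symmetric dimer has to be desymmetrised.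

Key step: step 5

Remark: 15 has no stereocentre; ring A is drawn as the enol tautomer of the target SMILES, which exchanges freely with its other enol forms; ring A locants follow the dienone name of 15 (C1 ketone, C2 butyryl, C3 enol, C4 bridge, C5 enol, C6 CMe2) and are kept for the aromatic precursors, while ring B carries chromene locants.

Step 1
Reactants: 1 phloroglucinol; 2 butyryl chloride
Product: 3 1-(2,4,6-trihydroxyphenyl)butan-1-one (butyrylphloroglucinol)
Conditions: AlCl3 (4 equiv), CH2Cl2/PhNO2, 0 to 45 °C; then ice, 1 M HCl
Reagents that add atoms: butyryl chloride 2, CCCC(=O)Cl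
Why: Friedel–Crafts acylation of a very electron-rich arene, in which any aryl ester formed first is carried on by Fries rearrangement and the chelated, deactivating ketone should hold the reaction at monoacylation.

Step 2
Reactants: 3 butyrylphloroglucinol; 4 3-methylbut-2-enal
Product: 6 1-(5,7-dihydroxy-2,2-dimethyl-2H-chromen-8-yl)butan-1-one, via dienone quinone methide 5 (not isolated)
Conditions: 4 (1.05 equiv), ethylenediammonium diacetate (20 mol %), THF, 65 °C
Reagents that add atoms: 3-methylbut-2-enal 4, CC(C)=CC=O
Why: Domino Knoevenagel-type condensation and oxa-6π electrocyclisation (formal [3+3] chromene annulation), in which the iminium form of 4 attacks one of the two equivalent free ring carbons, loss of water gives 5, and 5 closes through the carbonyl oxygen next to the acyl-bearing carbon, the mode expected to dominate for acylphloroglucinols because the other ortho hydroxyl keeps the ketone chelate, while the new ether lowers ring reactivity and slows a second annulation.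

Step 3
Reactants: 6 8-butyryl-5,7-dihydroxy-2,2-dimethylchromene; 7 formaldehyde (as paraformaldehyde); 8 dimethylamine
Product: 9 1-{6-[(dimethylamino)methyl]-5,7-dihydroxy-2,2-dimethyl-2H-chromen-8-yl}butan-1-one
Conditions: (CH2O)n (1.5 equiv), Me2NH (2 M in MeOH, 2 equiv), MeOH, rt, 30 min; then 6 added slowly, 0 °C to rt; volatiles removed in vacuo
Reagents that add atoms: formaldehyde 7, C=O; dimethylamine 8, CNC
Why: Phenol Mannich reaction at C6 of ring B, the only unsubstituted aromatic carbon of 6 and flanked by two hydroxyls, with inverse addition into the premixed aminomethylating agent so that 6 cannot intercept its own Mannich base.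

Step 4
Reactants: 9 Mannich base; 3 butyrylphloroglucinol
Product: 11 1-{3-[(8-butanoyl-5,7-dihydroxy-2,2-dimethyl-2H-chromen-6-yl)methyl]-2,4,6-trihydroxyphenyl}butan-1-one (aromatic ring A precursor), via ring B quinone methide 10 (not isolated)
Conditions: 9 added in portions to 3 (3 equiv), 1,4-dioxane, 90 °C, Ar sweep; dilute acid wash, excess 3 recovered
Reagents that add atoms: none
Why: Thermal retro-Mannich loss of Me2NH gives ortho-quinone methide 10, and Michael-type C-addition of 3 at one of its two equivalent free carbons with rearomatisation forms the CH2 bridge, the classical Mannich-base route to unsymmetrical methylene-bridged phloroglucinols, the excess of 3 keeping 11 from adding to a second molecule of 10.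

Step 5
Reactants: 11 aromatic ring A precursor; 12 iodomethane
Product: 15 target, via ring A monomethyl compound 13 (not isolated), via sodium enolate of the target 14 (not isolated)
Conditions: NaOMe (5 equiv), MeI (2.2 equiv, added slowly), degassed MeOH, 0 °C to rt, Ar; then cold 1 M HCl to pH 2
Reagents that add atoms: iodomethane 12, CI
Why: NaOMe turns ring A of 11 into a polyphenoxide whose C6, the only hydrogen-bearing carbon of either benzene ring and flanked by two oxygen-bearing carbons, displaces iodide from MeI (SN2); the dienone formed tautomerises back to aromatic 13, which is methylated again at C6, and since that carbon is now quaternary the ring cannot rearomatise and rests as β-triketone enolate 14 until HCl releases 15. The closest known reaction type is the alkylative dearomatisation of acylphloroglucinols with MeI and NaOMe that gives acylfilicinic acids. No ring is closed and no stereocentre arises, because C6 ends up with two identical methyl groups. The step needs carbon over oxygen alkylation, ring A over ring B, C6 of ring A over the bridge-bearing carbons (C4 of ring A, C6 of ring B) in the second methylation, and a stop after two methyl groups. Hydrogen-bonding MeOH shields the oxygens, ring B has no free carbon and only two hydroxyls (one tied up in the ketone chelate), the bulky arylmethyl group screens the bridge-bearing carbons while the methyl-bearing C6 stays open, and the charge of 14 is spread over the triketone, so with MeI held near two equivalents a third alkylation should be slow. Low temperature, a short reaction time and exclusion of air hold back base-induced retro-Michael cleavage of the CH2 bridge (partner exchange) and oxidation of the phenoxides.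

Compound list
1 | phloroglucinol | Oc1cc(O)cc(O)c1 | starting material
2 | butyryl chloride | CCCC(=O)Cl | starting material
3 | 1-(2,4,6-trihydroxyphenyl)butan-1-one (butyrylphloroglucinol) | CCCC(=O)c1c(O)cc(O)cc1O | intermediate
4 | 3-methylbut-2-enal | CC(C)=CC=O | starting material
5 | (6Z)-2-butanoyl-3,5-dihydroxy-6-(3-methylbut-2-en-1-ylidene)cyclohexa-2,4-dien-1-one, alkenyl arm syn to the C1 carbonyl (not isolated) | CCCC(=O)C1=C(O)C=C(O)/C(=C/C=C(C)C)C1=O | intermediate
6 | 1-(5,7-dihydroxy-2,2-dimethyl-2H-chromen-8-yl)butan-1-one | CCCC(=O)c1c(O)cc(O)c2C=CC(C)(C)Oc12 | intermediate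
7 | formaldehyde (used as paraformaldehyde) | C=O | starting material
8 | dimethylamine | CNC | starting material
9 | 1-{6-[(dimethylamino)methyl]-5,7-dihydroxy-2,2-dimethyl-2H-chromen-8-yl}butan-1-one | CCCC(=O)c1c(O)c(CN(C)C)c(O)c2C=CC(C)(C)Oc12 | intermediate
10 | 8-butanoyl-7-hydroxy-2,2-dimethyl-6-methylidene-2H-chromen-5(6H)-one (not isolated) | CCCC(=O)C1=C(O)C(=C)C(=O)C2=C1OC(C)(C)C=C2 | intermediate
11 | 1-{3-[(8-butanoyl-5,7-dihydroxy-2,2-dimethyl-2H-chromen-6-yl)methyl]-2,4,6-trihydroxyphenyl}butan-1-one | CCCC(=O)c1c(O)cc(O)c(Cc2c(O)c3c(c(C(=O)CCC)c2O)OC(C)(C)C=C3)c1O | intermediate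
12 | iodomethane | CI | starting material
13 | 1-{3-[(8-butanoyl-5,7-dihydroxy-2,2-dimethyl-2H-chromen-6-yl)methyl]-2,4,6-trihydroxy-5-methylphenyl}butan-1-one (not isolated) | CCCC(=O)c1c(O)c(C)c(O)c(Cc2c(O)c3c(c(C(=O)CCC)c2O)OC(C)(C)C=C3)c1O | intermediate
14 | sodium enolate of the target, drawn as the monosodium salt although further phenol sites are ionised in the flask (not isolated) | CCCC(=O)C1=C([O-])C(Cc2c(O)c3c(c(C(=O)CCC)c2O)OC(C)(C)C=C3)=C(O)C(C)(C)C1=O.[Na+] | intermediate
15 | 2-butanoyl-4-[(8-butanoyl-5,7-dihydroxy-2,2-dimethyl-2H-chromen-6-yl)methyl]-3,5-dihydroxy-6,6-dimethylcyclohexa-2,4-dien-1-one | CCCC(=O)C1=C(O)C(Cc2c(O)c3c(c(C(=O)CCC)c2O)OC(C)(C)C=C3)=C(O)C(C)(C)C1=O | target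

Total step count: 5
Longest linear sequence: 5 steps (1 to 3 to 6 to 9 to 11 to 15); compound 3 is used twice.

Steps most likely to fail

**Step 5.**
- Methylation may not stay on C6 of ring A. The second or a third methyl group may go to a bridge-bearing carbon or to oxygen.
- Methoxide may also cleave the CH2 bridge by retro-Michael reaction, so that the two halves exchange partners.
- Fallback, setting out from 3 (with 9 as partner) and rejoining at 15: the gem-dimethylation is moved to the monomer.
- Compound 3 is treated with NaOMe and MeI in MeOH to give butyrylfilicinic acid F1, in which only one ring competes for the electrophile.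
- F1 has a single free ring carbon. It is heated with Mannich base 9 in dioxane, so that quinone methide 10 is captured at that carbon and 15 forms directly.

**Step 2.**
- The electrocyclisation may close through the oxygen para to the ketone instead of the one next to the acyl-bearing carbon.
- A second annulation may also consume the product.
- The isomer should be assigned by HMBC before it is carried on.
- Fallback, setting out from 3 and rejoining at 6: the para hydroxyl, the most acidic and the only non-chelated one, is blocked first.
- MOMCl (1 equiv) and iPr2NEt in CH2Cl2 at 0 °C should give 1-[2,6-dihydroxy-4-(methoxymethoxy)phenyl]butan-1-one F2.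
- Annulation of F2 with 4 and ethylenediammonium diacetate can then close only through an ortho oxygen. It should give 1-[7-hydroxy-5-(methoxymethoxy)-2,2-dimethyl-2H-chromen-8-yl]butan-1-one F3.
- HCl in MeOH at rt to 40 °C removes the acetal and returns 6.

**Step 4.**
- The product may add to further quinone methide and grow into oligomers.
- The Mannich base may condense with itself.
- Prolonged heating with amine may let the halves exchange.
- Fallback, setting out from 3 and rejoining at 11: the bridge is made before the pyran ring.
- Two molecules of 3 are joined with one of formaldehyde 7 (dilute aqueous KOH, rt, then acid) to give methylenebis(butyrylphloroglucinol) F4.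
- F4 is annulated once with 4 (1 equiv) and ethylenediammonium diacetate in THF. Compound 11 is then separated from unreacted and doubly annulated material.
- This order avoids the Mannich base altogether but accepts a statistical mono-annulation.

Further compounds
F1 | step 5 | 2-butanoyl-3,5-dihydroxy-6,6-dimethylcyclohexa-2,4-dien-1-one (butyrylfilicinic acid) | CCCC(=O)C1=C(O)C=C(O)C(C)(C)C1=O
F2 | step 2 | 1-[2,6-dihydroxy-4-(methoxymethoxy)phenyl]butan-1-one | CCCC(=O)c1c(O)cc(OCOC)cc1O
F3 | step 2 | 1-[7-hydroxy-5-(methoxymethoxy)-2,2-dimethyl-2H-chromen-8-yl]butan-1-one | CCCC(=O)c1c(O)cc(OCOC)c2C=CC(C)(C)Oc12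
F4 | step 4 | 1,1'-[methylenebis(2,4,6-trihydroxybenzene-3,1-diyl)]di(butan-1-one) (methylenebis(butyrylphloroglucinol)) | CCCC(=O)c1c(O)cc(O)c(Cc2c(O)cc(O)c(C(=O)CCC)c2O)c1O
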